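A closed, stirred vessel takes electrophile and nucleophile at constant temperature under a held level of gas, and two earlier runs show how far the nucleophile goes.

in all of them: gas 0.49 mM (held)

| flask | electrophile | nucleophile | remark | time |
|---|---|---|---|---|
| epsilon | 14 mM | 25 mM | run made earlier |  |
| zeta | 47 mM | 25 mM | run made earlier |  |
| elm | 10 mM | 25.0 mM |  | 3.0 min |
| maple | 40 mM | 25.0 mM |  | 10 min |

| run | time / min | target / % | electrophile / % |
|---|---|---|---|
| epsilon | 0.500 | 12.3 | 86.6 |
| epsilon | 1.00 | 21.3 | 76.2 |
| epsilon | 1.50 | 28.7 | 67.4 |
| epsilon | 2.00 | 35.1 | 61.5 |
| epsilon | 2.50 | 40.7 | 55.5 |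
| epsilon | 3.00 | 43.7 | 50.8 |
| zeta | 0.250 | 5.6 | 93.3 |
| zeta | 0.417 | 9.2 | 90.0 |
| zeta | 0.667 | 12.6 | 84.9 |
| zeta | 1.00 | 16.2 | 81.0 |
| zeta | 2.00 | 22.7 | 72.5 |
| zeta | 3.00 | 26.7 | 67.9 |

(scatter of a reading: 0.3 percentage points)

- the analysis behind the earlier runs scatters by 0.3 percentage points, standard deviation
- at the start none of the gas is in solution

* which of the two ends with the higher amount of target, in percent of the electrophile charged ("neither" if they lie within 2 percentage points) (elm / maple / neither)
* target at the end, in percent of the electrophile charged, elm
* target at the end, in percent of the electrophile charged, maple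

The first epsilon reading gives a rough pseudo-first-order rate of target formation, taken on the electrophile charged, 0.246 min⁻¹, at nearly full nucleophile. One nucleophile per target would let maple reach 62.5%. But between zeta's last two readings the rate per electrophile present is 0.0570 min⁻¹, lower, and with rate proportional to free nucleophile this means:

free nucleophile = 5.79 mM, with target at 11.6 mM

cost = (charge − free nucleophile) / target = 1.65

This is the nucleophile cost, nucleophile gone per target formed. It rests on a difference of two readings, yet their scatter moves free nucleophile by 0.614 mM, which is tolerable. Dividing the charge by the cost gives the reach: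

reach, maple = nucleophile charged / (cost × electrophile charged) = 37.8%

Is the time enough? Beyond zeta's last reading, the reach needs a further 2.56 mM of target, which takes an estimated 1.36 min if zeta's late pace held, less than maple's time, though that pace is itself falling. So maple, with nucleophile as limiting reagent, is reckoned here at the reach.

In elm the reach is 151%, above the whole charge, so time is reckoned first: 52.2% at full nucleophile. But nucleophile falls meanwhile, by an estimated 4.32 mM on average, and this correction gives:

target, elm = 45.7%

The forecast, close to this but not the same, names elm, with 47% for elm and 37% for maple: “Maple starts like zeta, reaching about 12 mM by 3 min, then stalls.”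

The flask gives elm, with 46.9% in elm and 38.8% in maple.

    electrophile + nucleophile → acid set free + target (k = 11.3 M⁻¹ min⁻¹)
    nucleophile + acid set free ⇌ protonated nucleophile, settled at all times (K = 2.20 × 10⁵ M⁻¹)
    acid set free + free base ⇌ salt of the base, settled at all times (K = 5.25 × 10⁵ M⁻¹)
    electrophile ⇌ dormant form (K = 0.387, k = 0.0286 min⁻¹)
    gas ⇌ free base, rate k5*(csat - [free base]) (kL = 350 min⁻¹)

The difference in electrophile charge is the main reason for maple's lower percentage: with that difference taken away, maple gives 76.0% instead of 38.8%. Acid set free by the reaction takes further nucleophile as protonated nucleophile, 8.18 mM in maple at 10.0 min. Removing that parking lifts maple from 38.8% to 56.2%, about what the tenfold time gives, 54.9%. Maple's own cost is 1.53. In the neighbour flask, which is maple with 160 mM of electrophile, the reach gives 9.44%. That flask gives 13.3%, with 0.92% of its nucleophile charge left unbound, at a cost of 1.16.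

The runs were generated by integration on assumed constants, and the scatter is random.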